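## The problem

Compound 25 is apigenin carrying a 2-carboxy-1-phenylethyl group at C8, and its one stereocentre, the (R)-configured methine of that side chain, bears a phenyl group, the fully substituted ring A and the CH2CO2H arm. No second stereocentre exists from which it could be relayed, so a chiral catalyst has to set it; as a diaryl methine it would ask that catalyst to tell two arenes apart unless it is made while one of them is not yet an arene. Ring A is a phloroglucinol whose three oxygens take three different roles (O1 of the pyranone, the 7-hydroxyl, the 5-hydroxyl), and the acyl carbon C4 must enter at C4a and not at C6, although these positions are electronically alike. C8 lies between C8a-O1 and C7-OH, and any free phenol ortho to the side chain closes onto the carboxyl as a 4-phenyldihydrocoumarin as soon as acid is present; this lactone has to be planned for, and the open hydroxy acid can only be released at the end without strong acid. The doubly benzylic methine on an electron-rich ring must be kept from strong oxidants and from hot strong acid, and the pyranone from hot alkali. The key step is possible because the second aryl group is an unsubstituted phenyl: its six carbons are the two of an ethynyl group plus the four of butadiene, so the centre can be set as a propargylic one, where alkynyl and aryl differ sharply, and the phenyl ring grown afterwards.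

## Retrosynthesis

The ester C-O bond between the side-chain carboxyl and O7 is formed in reverse first, taking 25 back to its own dihydrocoumarin 24. A methyl or tert-butyl ester was rejected because every acidic step would convert it into this lactone anyway. The lactone masks the carboxyl and the 7-hydroxyl in one ring, and the forward step only has to hydrolyse an activated aryl ester and acidify without re-closing it.

The two O-CH3 bonds at C5 and C4' are cut next (24 from 23). Methyl ethers are kept to the end because these oxygens must pass through Lewis acid and iodine in hot DMSO. The forward reaction is a BBr3 demethylation that should leave the aryl lactone in place.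

Ring C is opened at O1-C2 and then at the C2-C3 double bond: 23 comes from chalcone 21 by oxidative cyclisation, and 21 from acetophenone 19 and 4-methoxybenzaldehyde 20 by aldol condensation. An aroyl-transfer (Baker-Venkataraman) sequence would need three steps and strong base beside an enolisable aryl lactone; the chalcone road needs two steps and only acid. In 19 one ortho oxygen is a methyl ether and the other oxygen on the ring is tied up in the lactone, so only one hydroxyl can close ring C.

The aryl-acyl bond C4a-C4 is cut (19 from 16). The single free hydroxyl of 16 directs a Fries shift to its only free ortho carbon. The precursor has lost the whole flavone and is a plain 4-phenyldihydrocoumarin.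

The lactone C-O bond and two methoxymethyl acetals are cut (16 from 14). The aryl group of 14 is symmetrical, with two identical protected oxygens flanking the methine, so whichever of them lactonises after deprotection (via 15), the same 16 results. This lactonisation tells O7 from O1 without any selective protection. A pattern with only one removable ortho group was rejected: freeing that hydroxyl would lactonise the oxygen that has to direct the acylation and become O1.

The phenyl ring is cut at two bonds, the one from the ipso carbon to one ortho carbon and the one from the other ortho carbon to its meta neighbour (14 from alkyne 11 and butadiene 12, through cyclohexadiene 13). Conjugate arylation of a diaryl-type acceptor was the alternative; the alkyne route makes the centre with an ethynyl group in place of an arene. The forward step must form the ring under neutral conditions and aromatise without touching the methine.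

The propargylic C-C bond is cut (11 from Meldrum's acid adduct 8, made from arylidene 6 and ethynyltrimethylsilane 7; 6 from aldehyde 4 and Meldrum's acid 5). This is the one step that must be enantioselective. The doubly activated acceptor is what makes a catalytic alkynylation feasible, and methanolysis with decarboxylation delivers the ester directly.

The formyl C-C bond is cut (4 from bis-ether 2 through aryllithium 3; 2 from 5-methoxyresorcinol 1). The two methoxymethyl groups serve as protecting groups and as the directing groups that place lithium, and then the formyl carbon, between them.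

## Roads not taken

Alternative 1: Ring A could be cut at C8-C8a and C4a-C5 and made by a Diels-Alder reaction. The diene would be tert-butyl (3S)-7-methoxy-3-phenyl-5,7-bis(trimethylsilyloxy)hepta-4,6-dienoate A2, which already carries the stereocentre. The dienophile would be 2-[4-(methoxymethoxy)phenyl]-5-(4-methylbenzenesulfinyl)-4H-pyran-4-one A3. The substituted terminus of A2 would bond to the carbon of A3 next to the ring oxygen, and the ketene acetal carbon of A2 to the sulfinyl-bearing carbon of A3. The adduct would aromatise in the same flask by shedding its sulfur, methoxy and silyl groups, giving tert-butyl (3R)-3-[5,7-dihydroxy-2-[4-(methoxymethoxy)phenyl]-4-oxo-4H-chromen-8-yl]-3-phenylpropanoate A1.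
- Merits: it is strongly convergent, every ring A oxygen is placed by construction, and no acylation regiochemistry arises. A3 is a simple achiral pyranone that already holds ring C and the second aryl group.
- Weak points: the new bond to C8a joins a diene terminus carrying a branched benzylic carbon to a carbon of A3 that bears oxygen, the most hindered pairing possible. Only the E-configured terminus of A2 can react, and the stereocentre of A2 still has to be made by an asymmetric step that this plan does not simplify.
- A1 has the free 7-hydroxyl beside a tert-butyl ester, so acidic deprotection would close the lactone and the ending would be the same as 24 to 25.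
- Comparison: if the cycloaddition worked, this road would have a shorter longest linear sequence and no Fries step, and in that it is better. The chosen plan sets against it close precedent for every step and a stereocentre made where the two competing groups differ most.

Alternative 2: A benzannulation of the Danheiser type would cut C8a-C8, C6-C7 and C4a-C8a. Irradiation of 1-diazo-3-methoxybut-3-en-2-one A5 would give, by Wolff rearrangement, 3-methoxybuta-1,3-dien-1-one A7. This ketene would add to tert-butyl (3R)-3-phenyl-5-(triisopropylsilyloxy)pent-4-ynoate A6. After (2+2) addition, four-electron ring opening, six-electron closure and tautomerisation the product would be tert-butyl (3R)-3-[2-hydroxy-4-methoxy-6-(triisopropylsilyloxy)phenyl]-3-phenylpropanoate A4.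
- Merits: the three oxygens emerge fully differentiated from the ring-forming step, which is better than the chosen plan's reliance on a symmetrical aryl group and a lactonisation. The propargylic centre of A6 would also be made on an unhindered phenyl-substituted acceptor, easier than step 4.
- Weak points: A6 requires an ester or terminal alkyne to be turned into a silyl ynol ether beside a second ester. A5 is a small, hazardous vinyl diazo ketone whose ketene A7 dimerises readily, and the step is photochemical.
- The differentiation cannot be used. Acylating A4 under Lewis acid would cleave the tert-butyl ester and lactonise the hydroxyl that must become O1; removing the silyl group first gives the same symmetrical dihydroxy arrangement as in 15.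
- Comparison: the step count is at best equal. The chosen plan offers a thermal, catalytic ring construction from a cheap four-carbon unit and no diazo compound.

Alternative 3: Ring C could be made in one step by cutting O1-C8a, C4a-C4 and O1-C2. Fluoride would convert methyl (3R)-3-[4,6-dimethoxy-2-(trifluoromethylsulfonyloxy)-3-(trimethylsilyl)phenyl]-3-phenylpropanoate A9 into the aryne methyl (3R)-3-(2,3-didehydro-4,6-dimethoxyphenyl)-3-phenylpropanoate A11. The coupling partner would be 3-(4-methoxyphenyl)prop-2-ynoic acid A10. The carboxylate of A10 would add through oxygen at C8a of A11, the aryl anion at C4a would take the acyl carbon, and the freed phenoxide would close onto the ynone. The product would be methyl (3R)-3-[5,7-dimethoxy-2-(4-methoxyphenyl)-4-oxo-4H-chromen-8-yl]-3-phenylpropanoate A8.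
- Merits: ring C forms in one operation against three steps (8 to 10) here, the C5 methoxy group steers the nucleophile to the correct aryne carbon, and no free phenol stands beside the side chain before the end. A10 is a simple acid that brings C2, C3, C4 and the second aryl group in one piece. In these respects it is better.
- Weak points: silicon and triflate must be placed at C4a and C8a of A9 and not at C6, which is the positional question of step 8 moved to an earlier stage. Attack at C8a is electronically preferred but lies next to the branched methine, and A11 may abstract the doubly benzylic hydrogen.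
- The stereocentre is not addressed, so A9 would still need the alkyne route or arene-arene discrimination. A8 then needs three demethylations and passes through the same lactone question as 24.
- Comparison: it is shorter after the diaryl ester if the aryne step works. The chosen plan sets against it unambiguous regiochemistry from symmetrical 14 and precedent for each step.

Key step: step 6

Assumption: the ligand antipodes used in step 4 and in the fallback to step 6 can be fixed in a first screen; the route is written for the ones that deliver the configuration drawn.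

## Route

Step 1
Reactants: 1 5-methoxybenzene-1,3-diol
Product: 2 1-methoxy-3,5-bis(methoxymethoxy)benzene
Conditions: MOMCl (2.5 equiv), iPr2NEt (3 equiv), CH2Cl2, 0 °C to 23 °C
Reagents that add atoms: chloromethyl methyl ether, COCCl
Why: O-alkylation of both phenols to mixed acetals; the methoxymethyl groups later direct lithiation and fall off in dilute acid.

Step 2
Reactants: 2 1-methoxy-3,5-bis(methoxymethoxy)benzene
Product: 4 4-methoxy-2,6-bis(methoxymethoxy)benzaldehyde, via aryllithium 3 (not isolated)
Conditions: n-BuLi (1.1 equiv), TMEDA, THF, 0 °C; then DMF, 0 °C to 23 °C; aq. NH4Cl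
Reagents that add atoms: N,N-dimethylformamide, CN(C)C=O
Why: Directed ortho-metalation; the carbon between the two methoxymethoxy groups has two chelating acetal oxygens and should be lithiated in preference to the carbons next to the methoxy group, and formylation with DMF then gives the symmetrical aldehyde.

Step 3
Reactants: 4 4-methoxy-2,6-bis(methoxymethoxy)benzaldehyde; 5 2,2-dimethyl-1,3-dioxane-4,6-dione (Meldrum's acid)
Product: 6 5-{[4-methoxy-2,6-bis(methoxymethoxy)phenyl]methylidene}-2,2-dimethyl-1,3-dioxane-4,6-dione
Conditions: pyrrolidine (10 mol %), AcOH (10 mol %), toluene, 4 Å molecular sieves, 50 °C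
Reagents that add atoms: none
Why: Knoevenagel condensation through the iminium ion of the aldehyde; di-ortho-alkoxy benzaldehydes are known to give stable arylidene Meldrum's acids, and the buffered catalyst spares the acetals.

Step 4
Reactants: 6 5-{[4-methoxy-2,6-bis(methoxymethoxy)phenyl]methylidene}-2,2-dimethyl-1,3-dioxane-4,6-dione; 7 ethynyltrimethylsilane
Product: 8 5-{(1S)-1-[4-methoxy-2,6-bis(methoxymethoxy)phenyl]-3-(trimethylsilyl)prop-2-yn-1-yl}-2,2-dimethyl-1,3-dioxane-4,6-dione
Conditions: [Rh(OAc)(C2H4)2]2 (2.5 mol %), 3,5-xylyl-MeO-BIPHEP (6 mol %, the antipode that gives the S adduct), 7 (3 equiv), 1,4-dioxane/H2O (10:1), 15 °C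
Reagents that add atoms: none
Why: Rhodium-catalysed asymmetric conjugate alkynylation of an arylidene Meldrum's acid: an alkynyl complex of monovalent rhodium adds across the doubly activated alkene and the rhodium enolate is protonated. The chiral bisphosphine selects the face and so sets the stereocentre (S here because the silylalkynyl group outranks the aryl group), and the bulky ligand and low temperature hold back alkyne dimerisation.

Step 5
Reactants: 8 5-{(1S)-1-[4-methoxy-2,6-bis(methoxymethoxy)phenyl]-3-(trimethylsilyl)prop-2-yn-1-yl}-2,2-dimethyl-1,3-dioxane-4,6-dione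
Product: 11 methyl (3R)-3-[4-methoxy-2,6-bis(methoxymethoxy)phenyl]pent-4-ynoate, via malonic half-ester 9 (not isolated), via silyl alkyne ester 10 (not isolated)
Conditions: MeOH/pyridine (1:4), 100 °C, sealed tube; then K2CO3 (20 mol %), MeOH, 23 °C
Reagents that add atoms: methanol, CO
Why: Methanol opens the dioxanedione with loss of acetone, the half-ester 9 decarboxylates in hot pyridine to 10, and catalytic methoxide then moves the silyl group from the alkyne carbon to methanol. The stereocentre is beta to the ester and not acidic; the descriptor changes from S to R only because ethynyl ranks below the aryl group.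

Step 6
Reactants: 11 methyl (3R)-3-[4-methoxy-2,6-bis(methoxymethoxy)phenyl]pent-4-ynoate; 12 buta-1,3-diene
Product: 14 methyl (3R)-3-[4-methoxy-2,6-bis(methoxymethoxy)phenyl]-3-phenylpropanoate, via cyclohexadiene 13 (not isolated)
Conditions: CoBr2(dppe) (10 mol %), Zn (20 mol %), ZnI2 (20 mol %), 12 (5 equiv), CH2Cl2, 23 °C, sealed vessel; then DDQ (1.1 equiv), toluene, 23 °C
Reagents that add atoms: none
Why: Zinc reduces divalent cobalt in CoBr2(dppe) to a monovalent species from which ZnI2 abstracts halide; the resulting cation binds butadiene 12 and the alkyne of 11, couples them oxidatively to a trivalent cobaltacycle and releases the 1,4-cyclohexadiene 13 by reductive elimination, which forms the two ring bonds (internal alkyne carbon to one diene terminus, terminal alkyne carbon to the other) and closes the six-membered ring as a metal-mediated (4+2) closure at room temperature. The closest known reaction type is the cobalt-catalysed neutral Diels-Alder reaction of unactivated terminal alkynes with 1,3-dienes followed by dehydrogenation with DDQ. DDQ then takes hydride from a doubly allylic CH2 of 13 and a proton is lost, which turns the ring into the phenyl group of 14. No stereocentre is created: the propargylic centre is neither deprotonated nor ionised under these neutral conditions and becomes the diaryl methine with its spatial arrangement unchanged (R in 11, 13 and 14). The step needs cross-cycloaddition to outrun alkyne cyclotrimerisation, which the excess of butadiene and the branched propargylic position should secure, and symmetrical butadiene leaves no regiochemical question. It also needs the oxidant to stop at the arene: the two ortho substituents hold the methine C-H in the plane of the electron-rich ring, where it is poorly activated for hydride loss, both phenols are capped so that no quinone methide can form, and only a slight excess of DDQ is used.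

Step 7
Reactants: 14 methyl (3R)-3-[4-methoxy-2,6-bis(methoxymethoxy)phenyl]-3-phenylpropanoate
Product: 16 (4R)-5-hydroxy-7-methoxy-4-phenyl-3,4-dihydro-2H-chromen-2-one, via dihydroxy ester 15 (not isolated)
Conditions: HCl (3 M), MeOH, 50 °C; then evaporate, TsOH·H2O (10 mol %), toluene, 90 °C
Reagents that add atoms: none
Why: Acid-catalysed acetal methanolysis frees both phenols, with the formaldehyde unit trapped as its dimethyl acetal, and acid-catalysed lactonisation then closes the six-membered ring with loss of methanol. The two hydroxyls of 15 are equivalent by rotation about the aryl-methine bond, so one lactone results and exactly one hydroxyl stays free.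

Step 8
Reactants: 16 (4R)-5-hydroxy-7-methoxy-4-phenyl-3,4-dihydro-2H-chromen-2-one
Product: 19 (4R)-6-acetyl-5-hydroxy-7-methoxy-4-phenyl-3,4-dihydro-2H-chromen-2-one, via aryl acetate 17 (not isolated), via difluoroboron chelate 18 (not isolated)
Conditions: Ac2O (1.5 equiv), BF3·OEt2 (3 equiv), 70 °C; then aq. NaOAc, MeOH, 60 °C
Reagents that add atoms: acetic anhydride, CC(=O)OC(C)=O
Why: O-acetylation followed by a BF3-mediated Fries rearrangement; the acyl group settles on the only carbon ortho to the hydroxyl, where the six-membered difluoroboron chelate 18 makes the ortho ketone the thermodynamic product, and aqueous acetate then breaks the chelate. The lactone is the stable form of the side chain under these conditions.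

Step 9
Reactants: 19 (4R)-6-acetyl-5-hydroxy-7-methoxy-4-phenyl-3,4-dihydro-2H-chromen-2-one; 20 4-methoxybenzaldehyde
Product: 21 (4R)-5-hydroxy-7-methoxy-6-[(2E)-3-(4-methoxyphenyl)prop-2-enoyl]-4-phenyl-3,4-dihydro-2H-chromen-2-one
Conditions: 20 (1.2 equiv), BF3·OEt2 (0.5 equiv), 1,4-dioxane, 23 °C
Reagents that add atoms: none
Why: Lewis acid-mediated Claisen-Schmidt condensation: the enol of the methyl ketone adds to the activated aldehyde and the aldol dehydrates to the E-enone. No base is present, so the lactone stays closed and keeps the oxygen para to the ketone acylated.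

Step 10
Reactants: 21 (4R)-5-hydroxy-7-methoxy-6-[(2E)-3-(4-methoxyphenyl)prop-2-enoyl]-4-phenyl-3,4-dihydro-2H-chromen-2-one
Product: 23 (10R)-5-methoxy-2-(4-methoxyphenyl)-10-phenyl-9,10-dihydro-4H,8H-pyrano[2,3-f]chromene-4,8-dione, via flavanone 22 (not isolated)
Conditions: I2 (10 mol %), DMSO, 120 °C
Reagents that add atoms: none
Why: Oxidative cyclisation of a 2'-hydroxychalcone: oxa-Michael closure gives flavanone 22, alpha-iodination and loss of HI give the pyranone, and DMSO reoxidises iodide. Only the hydroxyl ortho to the enone is free, so only the required ring can form.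

Step 11
Reactants: 23 (10R)-5-methoxy-2-(4-methoxyphenyl)-10-phenyl-9,10-dihydro-4H,8H-pyrano[2,3-f]chromene-4,8-dione
Product: 24 (10R)-5-hydroxy-2-(4-hydroxyphenyl)-10-phenyl-9,10-dihydro-4H,8H-pyrano[2,3-f]chromene-4,8-dione
Conditions: BBr3 (6 equiv), CH2Cl2, -78 °C to 23 °C; then H2O, 0 °C
Reagents that add atoms: none
Why: Lewis acid cleavage of aryl methyl ethers; the methoxy group peri to the carbonyl goes first and the anisole-type ether needs the excess. The aryl lactone has no alkyl-oxygen bond to cleave and should survive.

Step 12
Reactants: 24 (10R)-5-hydroxy-2-(4-hydroxyphenyl)-10-phenyl-9,10-dihydro-4H,8H-pyrano[2,3-f]chromene-4,8-dione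
Product: 25 (3R)-3-[5,7-dihydroxy-2-(4-hydroxyphenyl)-4-oxo-4H-chromen-8-yl]-3-phenylpropanoic acid
Conditions: LiOH (4 equiv), THF/H2O (2:1), 0 °C to 23 °C; then 1 M HCl to pH 3-4, 0 °C
Reagents that add atoms: lithium hydroxide, [Li+].[OH-]
Why: Saponification of an aryl ester; the departing 7-oxide is a vinylogous carboxylate, so opening should be fast in the cold and re-closure slow. Mild acidification and evaporation without heat should give the open hydroxy acid, with the stereocentre (beta to the carboxylate) untouched.

## Compound list

1 | 5-methoxybenzene-1,3-diol | COc1cc(O)cc(O)c1 | starting material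
2 | 1-methoxy-3,5-bis(methoxymethoxy)benzene | COCOc1cc(OC)cc(OCOC)c1 | intermediate
3 | [4-methoxy-2,6-bis(methoxymethoxy)phenyl]lithium | [Li]c1c(OCOC)cc(OC)cc1OCOC | intermediate
4 | 4-methoxy-2,6-bis(methoxymethoxy)benzaldehyde | COCOc1cc(OC)cc(OCOC)c1C=O | intermediate
5 | 2,2-dimethyl-1,3-dioxane-4,6-dione (Meldrum's acid) | CC1(C)OC(=O)CC(=O)O1 | starting material
6 | 5-{[4-methoxy-2,6-bis(methoxymethoxy)phenyl]methylidene}-2,2-dimethyl-1,3-dioxane-4,6-dione | CC1(C)OC(=O)C(=Cc2c(OCOC)cc(OC)cc2OCOC)C(=O)O1 | intermediate
7 | ethynyltrimethylsilane | C#C[Si](C)(C)C | starting material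
8 | 5-{(1S)-1-[4-methoxy-2,6-bis(methoxymethoxy)phenyl]-3-(trimethylsilyl)prop-2-yn-1-yl}-2,2-dimethyl-1,3-dioxane-4,6-dione | CC1(C)OC(=O)C([C@H](C#C[Si](C)(C)C)c2c(OCOC)cc(OC)cc2OCOC)C(=O)O1 | intermediate
9 | (3S)-2-(methoxycarbonyl)-3-[4-methoxy-2,6-bis(methoxymethoxy)phenyl]-5-(trimethylsilyl)pent-4-ynoic acid (both C2 epimers) | COC(=O)C(C(O)=O)[C@H](C#C[Si](C)(C)C)c1c(OCOC)cc(OC)cc1OCOC | intermediate
10 | methyl (3S)-3-[4-methoxy-2,6-bis(methoxymethoxy)phenyl]-5-(trimethylsilyl)pent-4-ynoate | COC(=O)C[C@H](C#C[Si](C)(C)C)c1c(OCOC)cc(OC)cc1OCOC | intermediate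
11 | methyl (3R)-3-[4-methoxy-2,6-bis(methoxymethoxy)phenyl]pent-4-ynoate | COC(=O)C[C@H](C#C)c1c(OCOC)cc(OC)cc1OCOC | intermediate
12 | buta-1,3-diene | C=CC=C | starting material
13 | methyl (3R)-3-(cyclohexa-1,4-dien-1-yl)-3-[4-methoxy-2,6-bis(methoxymethoxy)phenyl]propanoate | COC(=O)C[C@H](C1=CCC=CC1)c1c(OCOC)cc(OC)cc1OCOC | intermediate
14 | methyl (3R)-3-[4-methoxy-2,6-bis(methoxymethoxy)phenyl]-3-phenylpropanoate | COC(=O)C[C@H](c1ccccc1)c1c(OCOC)cc(OC)cc1OCOC | intermediate
15 | methyl (3R)-3-(2,6-dihydroxy-4-methoxyphenyl)-3-phenylpropanoate | COC(=O)C[C@H](c1ccccc1)c1c(O)cc(OC)cc1O | intermediate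
16 | (4R)-5-hydroxy-7-methoxy-4-phenyl-3,4-dihydro-2H-chromen-2-one | O=C1C[C@H](c2ccccc2)c2c(O)cc(OC)cc2O1 | intermediate
17 | (4R)-7-methoxy-2-oxo-4-phenyl-3,4-dihydro-2H-chromen-5-yl acetate | O=C1C[C@H](c2ccccc2)c2c(OC(C)=O)cc(OC)cc2O1 | intermediate
18 | difluoroboron chelate of (4R)-6-acetyl-5-hydroxy-7-methoxy-4-phenyl-3,4-dihydro-2H-chromen-2-one (boron bound to the phenolic and the ketone oxygen) | O=C1C[C@H](c2ccccc2)c2c3O[B-](F)(F)[O+]=C(C)c3c(OC)cc2O1 | intermediate
19 | (4R)-6-acetyl-5-hydroxy-7-methoxy-4-phenyl-3,4-dihydro-2H-chromen-2-one | O=C1C[C@H](c2ccccc2)c2c(O)c(C(C)=O)c(OC)cc2O1 | intermediate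
20 | 4-methoxybenzaldehyde | COc1ccc(C=O)cc1 | starting material
21 | (4R)-5-hydroxy-7-methoxy-6-[(2E)-3-(4-methoxyphenyl)prop-2-enoyl]-4-phenyl-3,4-dihydro-2H-chromen-2-one | O=C1C[C@H](c2ccccc2)c2c(O)c(C(=O)/C=C/c3ccc(OC)cc3)c(OC)cc2O1 | intermediate
22 | (10R)-5-methoxy-2-(4-methoxyphenyl)-10-phenyl-2,3,9,10-tetrahydro-4H,8H-pyrano[2,3-f]chromene-4,8-dione (both C2 epimers) | O=C1C[C@H](c2ccccc2)c2c(O1)cc(OC)c1C(=O)CC(c3ccc(OC)cc3)Oc21 | intermediate
23 | (10R)-5-methoxy-2-(4-methoxyphenyl)-10-phenyl-9,10-dihydro-4H,8H-pyrano[2,3-f]chromene-4,8-dione | O=C1C[C@H](c2ccccc2)c2c(O1)cc(OC)c1c(=O)cc(-c3ccc(OC)cc3)oc21 | intermediate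
24 | (10R)-5-hydroxy-2-(4-hydroxyphenyl)-10-phenyl-9,10-dihydro-4H,8H-pyrano[2,3-f]chromene-4,8-dione | O=C1C[C@H](c2ccccc2)c2c(O1)cc(O)c1c(=O)cc(-c3ccc(O)cc3)oc21 | intermediate
25 | (3R)-3-[5,7-dihydroxy-2-(4-hydroxyphenyl)-4-oxo-4H-chromen-8-yl]-3-phenylpropanoic acid | O=C(O)C[C@H](c1ccccc1)c1c(O)cc(O)c2c(=O)cc(-c3ccc(O)cc3)oc12 | target

## Step count and least certain steps

Total: 12 steps. Longest linear sequence: 12 steps, from 1 to 25.

Step 6 (key step). The catalyst derived from CoBr2(dppe) may couple the hindered terminal alkyne with itself faster than with butadiene. ZnI2 may strip a methoxymethyl group, exposing a phenol that the quinone then oxidises, or the oxidant may attack the electron-rich ring. The fallback gives up the ring construction and sets out from 6. Conjugate arylation with PhB(OH)2, Rh(acac)(C2H4)2 and the antipode of 2,5-diphenylbicyclo[2.2.2]octa-2,5-diene that gives the R adduct (aq. KOH, 1,4-dioxane) should give 5-{(R)-[4-methoxy-2,6-bis(methoxymethoxy)phenyl](phenyl)methyl}-2,2-dimethyl-1,3-dioxane-4,6-dione F1. Heating F1 in MeOH/pyridine passes through (3R)-2-(methoxycarbonyl)-3-[4-methoxy-2,6-bis(methoxymethoxy)phenyl]-3-phenylpropanoic acid F2 and comes back to the route at 14. The catalyst then has to tell two arenes apart, helped by their very different size.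

Step 4. Addition to the twisted, electron-rich, di-ortho-substituted acceptor may be slow and poorly face-selective, and alkyne dimerisation may take over. The fallback replaces catalysis by resolution and sets out from 6. [(Trimethylsilyl)ethynyl]magnesium bromide (THF, -40 °C; aq. NH4Cl) should give racemic 5-{1-[4-methoxy-2,6-bis(methoxymethoxy)phenyl]-3-(trimethylsilyl)prop-2-yn-1-yl}-2,2-dimethyl-1,3-dioxane-4,6-dione F3. Chromatography on an amylose tris(3,5-dimethylphenylcarbamate) phase separates F3 into 8, where the route is rejoined, and 5-{(1R)-1-[4-methoxy-2,6-bis(methoxymethoxy)phenyl]-3-(trimethylsilyl)prop-2-yn-1-yl}-2,2-dimethyl-1,3-dioxane-4,6-dione F4, which is set aside.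

Step 8. The acyl group may migrate to the carbon para to the hydroxyl instead of the ortho carbon, and the hot Lewis acid may erode the configuration by reversible ipso-protonation of the electron-rich ring. Para-acylation is less damaging than it looks, because both modes of acylation converge on one open hydroxy acid whose re-lactonisation should favour the unchelated hydroxyl, but an ortho-specific method is the cleaner answer. The fallback sets out from 16 and uses an ortho-specific formylation. MgCl2, Et3N and paraformaldehyde in MeCN at 80 °C should give (4R)-5-hydroxy-7-methoxy-2-oxo-4-phenyl-3,4-dihydro-2H-chromene-6-carbaldehyde F5. MeTi(OiPr)3 (THF, -30 °C to 0 °C) adds to the aldehyde but not the lactone, giving (4R)-5-hydroxy-6-(1-hydroxyethyl)-7-methoxy-4-phenyl-3,4-dihydro-2H-chromen-2-one F6 as a mixture of carbinol epimers. MnO2 in CH2Cl2 oxidises F6 and the route is rejoined at 19.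

Step 9. The acid-mediated condensation may stall at the chelated ketone, or the electron-rich enone may react further by hydroarylation or oligomerisation. The fallback builds ring C by aroyl transfer, sets out from 19 and bypasses step 10 as well. 4-Methoxybenzoyl chloride in pyridine should give (4R)-6-acetyl-7-methoxy-2-oxo-4-phenyl-3,4-dihydro-2H-chromen-5-yl 4-methoxybenzoate F7. NaH in THF (0 °C to 40 °C, then aq. HCl) effects the Baker-Venkataraman shift to (4R)-5-hydroxy-7-methoxy-6-[3-(4-methoxyphenyl)-3-oxopropanoyl]-4-phenyl-3,4-dihydro-2H-chromen-2-one F8. Cyclodehydration of F8 with catalytic H2SO4 in AcOH at 90 °C comes back to the route at 23.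

Step 12. The lactone may re-close during acidification or concentration, and the pyranone ring may open if the base is too strong or too warm. The fallback frees the acid under neutral conditions and sets out from 24. Ring opening with benzyl alcohol (Et3N, catalytic DMAP, THF, 40 °C) should give benzyl (3R)-3-[5,7-dihydroxy-2-(4-hydroxyphenyl)-4-oxo-4H-chromen-8-yl]-3-phenylpropanoate F9. Hydrogenolysis of F9 (H2, Pd/C, EtOAc, 23 °C) arrives at 25 without any acid.

## Further compounds

F1 | step 6 | 5-{(R)-[4-methoxy-2,6-bis(methoxymethoxy)phenyl](phenyl)methyl}-2,2-dimethyl-1,3-dioxane-4,6-dione | CC1(C)OC(=O)C([C@H](c2ccccc2)c2c(OCOC)cc(OC)cc2OCOC)C(=O)O1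
F2 | step 6 | (3R)-2-(methoxycarbonyl)-3-[4-methoxy-2,6-bis(methoxymethoxy)phenyl]-3-phenylpropanoic acid (both C2 epimers) | COC(=O)C(C(O)=O)[C@H](c1ccccc1)c1c(OCOC)cc(OC)cc1OCOC
F3 | step 4 | racemic 5-{1-[4-methoxy-2,6-bis(methoxymethoxy)phenyl]-3-(trimethylsilyl)prop-2-yn-1-yl}-2,2-dimethyl-1,3-dioxane-4,6-dione | CC1(C)OC(=O)C(C(C#C[Si](C)(C)C)c2c(OCOC)cc(OC)cc2OCOC)C(=O)O1
F4 | step 4 | 5-{(1R)-1-[4-methoxy-2,6-bis(methoxymethoxy)phenyl]-3-(trimethylsilyl)prop-2-yn-1-yl}-2,2-dimethyl-1,3-dioxane-4,6-dione | CC1(C)OC(=O)C([C@@H](C#C[Si](C)(C)C)c2c(OCOC)cc(OC)cc2OCOC)C(=O)O1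
F5 | step 8 | (4R)-5-hydroxy-7-methoxy-2-oxo-4-phenyl-3,4-dihydro-2H-chromene-6-carbaldehyde | O=C1C[C@H](c2ccccc2)c2c(O)c(C=O)c(OC)cc2O1
F6 | step 8 | (4R)-5-hydroxy-6-(1-hydroxyethyl)-7-methoxy-4-phenyl-3,4-dihydro-2H-chromen-2-one (both carbinol epimers) | O=C1C[C@H](c2ccccc2)c2c(O)c(C(C)O)c(OC)cc2O1
F7 | step 9 | (4R)-6-acetyl-7-methoxy-2-oxo-4-phenyl-3,4-dihydro-2H-chromen-5-yl 4-methoxybenzoate | O=C1C[C@H](c2ccccc2)c2c(OC(=O)c3ccc(OC)cc3)c(C(C)=O)c(OC)cc2O1
F8 | step 9 | (4R)-5-hydroxy-7-methoxy-6-[3-(4-methoxyphenyl)-3-oxopropanoyl]-4-phenyl-3,4-dihydro-2H-chromen-2-one | O=C1C[C@H](c2ccccc2)c2c(O)c(C(=O)CC(=O)c3ccc(OC)cc3)c(OC)cc2O1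
F9 | step 12 | benzyl (3R)-3-[5,7-dihydroxy-2-(4-hydroxyphenyl)-4-oxo-4H-chromen-8-yl]-3-phenylpropanoate | O=C(OCc1ccccc1)C[C@H](c1ccccc1)c1c(O)cc(O)c2c(=O)cc(-c3ccc(O)cc3)oc12
A1 | alternative 1 | tert-butyl (3R)-3-[5,7-dihydroxy-2-[4-(methoxymethoxy)phenyl]-4-oxo-4H-chromen-8-yl]-3-phenylpropanoate | CC(C)(C)OC(=O)C[C@H](c1ccccc1)c1c(O)cc(O)c2c(=O)cc(-c3ccc(OCOC)cc3)oc12
A2 | alternative 1 | tert-butyl (3S)-7-methoxy-3-phenyl-5,7-bis(trimethylsilyloxy)hepta-4,6-dienoate | CC(C)(C)OC(=O)C[C@H](c1ccccc1)C=C(O[Si](C)(C)C)C=C(OC)O[Si](C)(C)C
A3 | alternative 1 | 2-[4-(methoxymethoxy)phenyl]-5-(4-methylbenzenesulfinyl)-4H-pyran-4-one | COCOc1ccc(cc1)-c1cc(=O)c(S(=O)c2ccc(C)cc2)co1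
A4 | alternative 2 | tert-butyl (3R)-3-[2-hydroxy-4-methoxy-6-(triisopropylsilyloxy)phenyl]-3-phenylpropanoate | CC(C)(C)OC(=O)C[C@H](c1ccccc1)c1c(O)cc(OC)cc1O[Si](C(C)C)(C(C)C)C(C)C
A5 | alternative 2 | 1-diazo-3-methoxybut-3-en-2-one | C=C(OC)C(=O)C=[N+]=[N-]
A6 | alternative 2 | tert-butyl (3R)-3-phenyl-5-(triisopropylsilyloxy)pent-4-ynoate | CC(C)(C)OC(=O)C[C@H](c1ccccc1)C#CO[Si](C(C)C)(C(C)C)C(C)C
A7 | alternative 2 | 3-methoxybuta-1,3-dien-1-one | C=C(OC)C=C=O
A8 | alternative 3 | methyl (3R)-3-[5,7-dimethoxy-2-(4-methoxyphenyl)-4-oxo-4H-chromen-8-yl]-3-phenylpropanoate | COC(=O)C[C@H](c1ccccc1)c1c(OC)cc(OC)c2c(=O)cc(-c3ccc(OC)cc3)oc12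
A9 | alternative 3 | methyl (3R)-3-[4,6-dimethoxy-2-(trifluoromethylsulfonyloxy)-3-(trimethylsilyl)phenyl]-3-phenylpropanoate | COC(=O)C[C@H](c1ccccc1)c1c(OS(=O)(=O)C(F)(F)F)c([Si](C)(C)C)c(OC)cc1OC
A10 | alternative 3 | 3-(4-methoxyphenyl)prop-2-ynoic acid | COc1ccc(cc1)C#CC(=O)O
A11 | alternative 3 | methyl (3R)-3-(2,3-didehydro-4,6-dimethoxyphenyl)-3-phenylpropanoate | COC(=O)C[C@H](c1ccccc1)C1=C(OC)C=C(OC)C#C1
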